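**Strategy.** The flavone is cut through its pyranone ring C. One palladium-mediated operation forms C4a–C4, C4–C3 and O1–C2: carbon monoxide becomes the C4 carbonyl between the iodinated C4a of a ring-A ortho-iodophenol (hydroxyl on C8a) and the terminal alkyne (future C3 and C2) carried by C5 of the dihydrobenzofuran, after which O1 closes onto C2. The step exploits the ortho relationship of O1 and the C4 carbonyl on ring A and the local symmetry of the 6-methylphloroglucinol ring. The alkyne partner is a penta-MOM (2S,3S)-2,3-diaryl-5-ethynyl-2,3-dihydrobenzofuran that already holds both stereocentres; the iodophenol derives from a symmetric bis-MOM methylphloroglucinol. C3 hydroxylation, O-methylation and MOM removal complete the route.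

Key step: step 14

Assumption 1: the (1R,4R,5R)-sulfide 9 is taken to deliver its benzylidene carbon with the facial sense that gives 2S; if its intrinsic preference is the opposite, the (1S,4S,5S)-enantiomer (from (S)-limonene) is used with no other change.
Assumption 2: isothiocineole 9 and 1-bromo-4-(methoxymethoxy)benzene 17 are taken as purchasable (9 is otherwise one step from (R)-limonene and sulfur, 17 one MOM protection from 4-bromophenol).

**Ring-A iodophenol**

Step 1
Reactants: 1 2-methylresorcinol (2-methylbenzene-1,3-diol)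
Product: 2 1,3-bis(methoxymethoxy)-2-methylbenzene
Conditions: MOMCl (2.5 equiv), i-Pr2NEt (3 equiv), CH2Cl2, 0 °C → rt
Reagents that add atoms: chloromethyl methyl ether, COCCl
Why: Both phenols are O-alkylated by the reactive α-chloro ether under amine base (Williamson-type MOM ether formation).

Step 2
Reactants: 2 1,3-bis(methoxymethoxy)-2-methylbenzene
Product: 4 3,5-bis(methoxymethoxy)-4-methylphenol, via aryl pinacol boronate 3 (not isolated)
Conditions: [Ir(OMe)(cod)]2 (1.5 mol %), dtbpy (3 mol %), B2pin2 (1.0 equiv), THF, 80 °C; then 30% H2O2, aq NaOH, 0 °C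
Reagents that add atoms: hydrogen peroxide, OO (the phenol oxygen); bis(pinacolato)diboron, CC1(C)OB(OC1(C)C)B1OC(C)(C)C(C)(C)O1 (boryl group of intermediate 3 only)
Why: Sterically governed iridium-catalysed C–H borylation of a 1,2,3-trisubstituted arene should occur only at the one C–H without an ortho substituent (para to methyl), and oxidation of the C–B bond gives the symmetric phenol (Miyaura–Hartwig borylation/oxidation).

Step 3
Reactants: 4 3,5-bis(methoxymethoxy)-4-methylphenol
Product: 5 2-iodo-3,5-bis(methoxymethoxy)-4-methylphenol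
Conditions: NIS (1.0 equiv), CH2Cl2, −20 → 0 °C, dark
Reagents that add atoms: N-iodosuccinimide, O=C1CCC(=O)N1I
Why: Electrophilic aromatic iodination goes ortho to the free hydroxyl; the para position is blocked by methyl and the two ortho positions are equivalent, so only one mono-iodide can form.

**Chiral sulfonium salt**

Step 4
Reactants: 6 3,5-dihydroxybenzyl alcohol
Product: 7 [3,5-bis(methoxymethoxy)phenyl]methanol
Conditions: MOMCl (2.2 equiv), K2CO3 (4 equiv), acetone, 0 °C → rt
Reagents that add atoms: chloromethyl methyl ether, COCCl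
Why: Carbonate deprotonates only the two phenols, so Williamson etherification should leave the benzylic alcohol free.

Step 5
Reactants: 7 [3,5-bis(methoxymethoxy)phenyl]methanol
Product: 8 1-(bromomethyl)-3,5-bis(methoxymethoxy)benzene
Conditions: CBr4, PPh3, CH2Cl2, 0 °C
Reagents that add atoms: carbon tetrabromide, BrC(Br)(Br)Br
Why: The Appel reaction converts the primary benzylic alcohol into the bromide under neutral conditions that spare the MOM acetals.

Step 6
Reactants: 8 1-(bromomethyl)-3,5-bis(methoxymethoxy)benzene; 9 (1R,4R,5R)-isothiocineole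
Product: 10 (1R,4R,5R)-6-[3,5-bis(methoxymethoxy)benzyl]-4,7,7-trimethyl-6-thiabicyclo[3.2.1]octan-6-ium triflate
Conditions: LiOTf (5 equiv), CH2Cl2/H2O, rt
Reagents that add atoms: lithium triflate, [Li+].[O-]S(=O)(=O)C(F)(F)F
Why: SN2 S-alkylation of the sulfide by the benzylic bromide is made irreversible by exchange of bromide for the non-nucleophilic triflate; the benzyl group enters on the less hindered face of sulfur.

**Dihydrobenzofuran alkyne**

Step 7
Reactants: 11 2,5-dihydroxybenzaldehyde
Product: 12 2,5-bis(methoxymethoxy)benzaldehyde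
Conditions: MOMCl (3 equiv), i-Pr2NEt (4 equiv), CH2Cl2, 0 → 40 °C
Reagents that add atoms: chloromethyl methyl ether, COCCl
Why: MOM ether formation on both phenols, the hydrogen-bonded 2-OH needing gentle warming.

Step 8
Reactants: 12 2,5-bis(methoxymethoxy)benzaldehyde
Product: 14 2,5-bis(methoxymethoxy)phenol, via aryl formate 13 (not isolated)
Conditions: mCPBA, CH2Cl2, 0 °C → rt; then K2CO3 (cat.), MeOH, rt
Reagents that add atoms: 3-chloroperbenzoic acid, OOC(=O)c1cccc(Cl)c1 (one oxygen)
Why: Baeyer–Villiger (Dakin-type) oxidation with migration of the electron-rich aryl group gives the formate, which is methanolysed to the phenol that will become O1.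

Step 9
Reactants: 14 2,5-bis(methoxymethoxy)phenol
Product: 15 4-bromo-2,5-bis(methoxymethoxy)phenol
Conditions: NBS (1.0 equiv), MeCN, −20 → 0 °C
Reagents that add atoms: N-bromosuccinimide, O=C1CCC(=O)N1Br
Why: Electrophilic bromination should go para to the free hydroxyl, the most activated and least hindered position; it has to precede attachment of the other electron-rich rings.

Step 10
Reactants: 15 4-bromo-2,5-bis(methoxymethoxy)phenol
Product: 16 5-bromo-2-hydroxy-3,6-bis(methoxymethoxy)benzaldehyde
Conditions: MgCl2, Et3N, (CH2O)n, MeCN, 80 °C; aq NH4Cl work-up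
Reagents that add atoms: formaldehyde (as paraformaldehyde), C=O
Why: Magnesium-phenoxide-directed ortho-formylation (Casnati–Skattebøl) delivers formaldehyde to the only free ortho position, and hydride transfer to a second formaldehyde gives the aldehyde.

Step 11
Reactants: 16 5-bromo-2-hydroxy-3,6-bis(methoxymethoxy)benzaldehyde; 17 1-bromo-4-(methoxymethoxy)benzene
Product: 20 rac-4-bromo-3,6-bis(methoxymethoxy)-2-{[4-(methoxymethoxy)phenyl](4-methylbenzenesulfonyl)methyl}phenol, via arylmagnesium bromide 18 (not isolated), via benzhydrol 19 (not isolated)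
Conditions: 17, Mg, THF; then 16 (0.45 equiv), −40 → 0 °C, aq NH4Cl; crude 19, TolSO2H (1.5 equiv), CH2Cl2, 0 °C → rt
Reagents that add atoms: 4-methylbenzenesulfinic acid, Cc1ccc(cc1)S(=O)O; magnesium, [Mg] (in intermediate 18 only)
Why: Grignard addition to the aldehyde gives the electron-rich benzhydrol, which ionises under the mild sulfinic acid and is captured at sulfur to give a storable sulfone; the benzylic centre is racemic and is erased in step 12.

Step 12
Reactants: 20 rac-4-bromo-3,6-bis(methoxymethoxy)-2-{[4-(methoxymethoxy)phenyl](4-methylbenzenesulfonyl)methyl}phenol; 10 (1R,4R,5R)-6-[3,5-bis(methoxymethoxy)benzyl]-4,7,7-trimethyl-6-thiabicyclo[3.2.1]octan-6-ium triflate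
Product: 24 (2S,3S)-5-bromo-2-[3,5-bis(methoxymethoxy)phenyl]-4,7-bis(methoxymethoxy)-3-[4-(methoxymethoxy)phenyl]-2,3-dihydro-1-benzofuran, via o-quinone methide 21 (not isolated), via sulfonium ylide 22 (not isolated), via betaine 23 (not isolated)
Conditions: 10 (1.3 equiv), Cs2CO3 (3 equiv), MeCN, −20 °C → rt, slow addition of 20
Reagents that add atoms: none
Why: Proposed new method: carbonate expels sulfinate from the phenoxide of 20 to give o-quinone methide 21 and deprotonates 10 to the semi-stabilised benzylide 22; the ylide carbon adds to the exocyclic carbon of 21 (1,4-addition that rearomatises ring B) and the phenoxide of betaine 23 displaces the sulfide in a 5-exo-tet SN2 with inversion; C2 is set by the chiral sulfide, whose ylide reacts through one conformer on one face as in its aldehyde epoxidations, and C3 by the anti approach of the two aryl groups that also gives trans-epoxides, so the trans-(2S,3S) ring is expected; the closest known reactions are the [4+1] annulation of o-quinone methides with carbonyl-stabilised sulfonium ylides and the epoxidation/aziridination with isothiocineole benzylides.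

Step 13
Reactants: 24 (2S,3S)-5-bromo-2-[3,5-bis(methoxymethoxy)phenyl]-4,7-bis(methoxymethoxy)-3-[4-(methoxymethoxy)phenyl]-2,3-dihydro-1-benzofuran
Product: 26 (2S,3S)-5-ethynyl-2-[3,5-bis(methoxymethoxy)phenyl]-4,7-bis(methoxymethoxy)-3-[4-(methoxymethoxy)phenyl]-2,3-dihydro-1-benzofuran, via TMS-alkyne 25 (not isolated)
Conditions: TMS-acetylene (2 equiv), PdCl2(PhCN)2 (5 mol %), P(t-Bu)3·HBF4 (10 mol %), CuI (5 mol %), i-Pr2NH, dioxane, 45 °C; then K2CO3, MeOH, rt
Reagents that add atoms: ethynyltrimethylsilane, C#C[Si](C)(C)C (the two alkyne carbons; silyl group in intermediate 25 only)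
Why: Sonogashira coupling with a bulky electron-rich phosphine suits the electron-rich ortho-substituted aryl bromide, and methanolysis removes the silyl group; neither stereocentre is touched.

**Key step and endgame**

Step 14
Reactants: 5 2-iodo-3,5-bis(methoxymethoxy)-4-methylphenol; 26 (2S,3S)-5-ethynyl-2-[3,5-bis(methoxymethoxy)phenyl]-4,7-bis(methoxymethoxy)-3-[4-(methoxymethoxy)phenyl]-2,3-dihydro-1-benzofuran; 27 carbon monoxide
Product: 30 2-{(2S,3S)-2-[3,5-bis(methoxymethoxy)phenyl]-4,7-bis(methoxymethoxy)-3-[4-(methoxymethoxy)phenyl]-2,3-dihydro-1-benzofuran-5-yl}-5,7-bis(methoxymethoxy)-6-methyl-4H-chromen-4-one, via alkynone 28 (not isolated), via enaminone 29 (not isolated)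
Conditions: PdCl2(PPh3)2 (5 mol %), dppp (5 mol %), thiourea (5 mol %), DBU (2 equiv), Et2NH, CO (balloon), 40 °C
Reagents that add atoms: diethylamine, CCNCC (in intermediate 29 only, released again on ring closure)
Why: Oxidative addition of Pd(0) into the C–I bond of 5, CO insertion to the aroyl–palladium and coupling with the terminal alkyne of 26 give the o-hydroxyaryl alkynone 28 (C4a–C4 and C4–C3), the closest known reaction being the carbonylative Sonogashira coupling of o-iodophenols to flavones. Diethylamine adds to the ynone to give enaminone 29, and the C8a hydroxyl then displaces the amine at C2, so the pyranone ring closes in the 6-endo sense by addition–elimination (O1–C2) and not by 5-exo attack to an aurone. No stereocentre is formed; C2 and C3 of the dihydrobenzofuran are remote, have no acidic or ionisable bond under amine base at 40 °C and should pass through unchanged. The step needs CO insertion to precede alkynylation and needs 6-endo closure: the CO atmosphere with a bidentate phosphine secures the first and the secondary amine the second. Regiochemistry on ring A is fixed by the substrate, because iodination of the symmetric phenol 4 can only place iodine between OH and OMOM, which puts the methyl group at C6 and the free hydroxyl at C8a.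

Step 15
Reactants: 30 hepta-MOM flavone (name as in step 14)
Product: 33 2-{(2S,3S)-2-[3,5-bis(methoxymethoxy)phenyl]-4,7-bis(methoxymethoxy)-3-[4-(methoxymethoxy)phenyl]-2,3-dihydro-1-benzofuran-5-yl}-3-hydroxy-5,7-bis(methoxymethoxy)-6-methyl-4H-chromen-4-one, via 3-lithioflavone 31 (not isolated), via 3-boronate 32 (not isolated)
Conditions: LDA (1.5 equiv), THF, −78 °C; B(OMe)3, −78 → 0 °C; AcOH, 30% H2O2, 0 °C → rt
Reagents that add atoms: hydrogen peroxide, OO (the C3 oxygen); trimethyl borate, COB(OC)OC (boron in intermediate 32 only); lithium diisopropylamide, [Li+].CC(C)[N-]C(C)C (lithium in intermediate 31 only)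
Why: The C3–H of a flavone, acidified by the C4 carbonyl and O1, is removed by LDA at low temperature; borylation and oxidative C–B to C–O exchange give the flavonol (known 3-hydroxylation of flavones by lithiation–borylation–oxidation).

Step 16
Reactants: 33 3-hydroxyflavone (name as in step 15)
Product: 34 2-{(2S,3S)-2-[3,5-bis(methoxymethoxy)phenyl]-4,7-bis(methoxymethoxy)-3-[4-(methoxymethoxy)phenyl]-2,3-dihydro-1-benzofuran-5-yl}-3-methoxy-5,7-bis(methoxymethoxy)-6-methyl-4H-chromen-4-one
Conditions: MeI (3 equiv), K2CO3, DMF, rt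
Reagents that add atoms: iodomethane, CI
Why: Williamson O-methylation of the only free hydroxyl in the molecule, the other seven being MOM ethers.

Step 17
Reactants: 34 3-methoxy hepta-MOM flavone (name as in step 16)
Product: 35 2-[(2S,3S)-2-(3,5-dihydroxyphenyl)-4,7-dihydroxy-3-(4-hydroxyphenyl)-2,3-dihydro-1-benzofuran-5-yl]-5,7-dihydroxy-3-methoxy-6-methyl-4H-chromen-4-one (target)
Conditions: 3 M HCl, MeOH/THF, 45 °C, argon
Reagents that add atoms: none
Why: Acid-catalysed transacetalisation to methanol removes all seven MOM groups; the C2–O1 benzylic ether has only meta-oxygenated aryl support and the methyl enol ether at C3 is not an acetal, so the ring, both stereocentres and the 3-OMe should survive.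

**Compound list**

1 | 2-methylresorcinol | Cc1c(O)cccc1O | starting material
2 | 1,3-bis(methoxymethoxy)-2-methylbenzene | Cc1c(OCOC)cccc1OCOC | intermediate
3 | 2-[3,5-bis(methoxymethoxy)-4-methylphenyl]-4,4,5,5-tetramethyl-1,3,2-dioxaborolane | Cc1c(OCOC)cc(B2OC(C)(C)C(C)(C)O2)cc1OCOC | intermediate (not isolated)
4 | 3,5-bis(methoxymethoxy)-4-methylphenol | Cc1c(OCOC)cc(O)cc1OCOC | intermediate
5 | 2-iodo-3,5-bis(methoxymethoxy)-4-methylphenol | Cc1c(OCOC)cc(O)c(I)c1OCOC | intermediate
6 | 3,5-dihydroxybenzyl alcohol | OCc1cc(O)cc(O)c1 | starting material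
7 | [3,5-bis(methoxymethoxy)phenyl]methanol | OCc1cc(OCOC)cc(OCOC)c1 | intermediate
8 | 1-(bromomethyl)-3,5-bis(methoxymethoxy)benzene | BrCc1cc(OCOC)cc(OCOC)c1 | intermediate
9 | (1R,4R,5R)-isothiocineole (4,7,7-trimethyl-6-thiabicyclo[3.2.1]octane) | C[C@@H]1CC[C@@H]2C[C@H]1SC2(C)C | starting material
10 | (1R,4R,5R)-6-[3,5-bis(methoxymethoxy)benzyl]-4,7,7-trimethyl-6-thiabicyclo[3.2.1]octan-6-ium triflate (configuration at sulfur not drawn) | C[C@@H]1CC[C@@H]2C[C@H]1[S+](Cc1cc(OCOC)cc(OCOC)c1)C2(C)C.[O-]S(=O)(=O)C(F)(F)F | intermediate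
11 | 2,5-dihydroxybenzaldehyde | O=Cc1cc(O)ccc1O | starting material
12 | 2,5-bis(methoxymethoxy)benzaldehyde | O=Cc1cc(OCOC)ccc1OCOC | intermediate
13 | 2,5-bis(methoxymethoxy)phenyl formate | O=COc1cc(OCOC)ccc1OCOC | intermediate (not isolated)
14 | 2,5-bis(methoxymethoxy)phenol | Oc1cc(OCOC)ccc1OCOC | intermediate
15 | 4-bromo-2,5-bis(methoxymethoxy)phenol | Oc1cc(OCOC)c(Br)cc1OCOC | intermediate
16 | 5-bromo-2-hydroxy-3,6-bis(methoxymethoxy)benzaldehyde | O=Cc1c(O)c(OCOC)cc(Br)c1OCOC | intermediate
17 | 1-bromo-4-(methoxymethoxy)benzene | COCOc1ccc(Br)cc1 | starting material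
18 | [4-(methoxymethoxy)phenyl]magnesium bromide | COCOc1ccc([Mg]Br)cc1 | intermediate (not isolated)
19 | rac-4-bromo-2-{hydroxy[4-(methoxymethoxy)phenyl]methyl}-3,6-bis(methoxymethoxy)phenol | OC(c1ccc(OCOC)cc1)c1c(O)c(OCOC)cc(Br)c1OCOC | intermediate (not isolated)
20 | rac-4-bromo-3,6-bis(methoxymethoxy)-2-{[4-(methoxymethoxy)phenyl](4-methylbenzenesulfonyl)methyl}phenol | Cc1ccc(cc1)S(=O)(=O)C(c1ccc(OCOC)cc1)c1c(O)c(OCOC)cc(Br)c1OCOC | intermediate
21 | 4-bromo-2,5-bis(methoxymethoxy)-6-[4-(methoxymethoxy)benzylidene]cyclohexa-2,4-dien-1-one | O=C1C(OCOC)=CC(Br)=C(OCOC)C1=Cc1ccc(OCOC)cc1 | intermediate (not isolated)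
22 | sulfonium benzylide derived from 10 | C[C@@H]1CC[C@@H]2C[C@H]1[S+]([CH-]c1cc(OCOC)cc(OCOC)c1)C2(C)C | intermediate (not isolated)
23 | phenoxide–sulfonium betaine from 21 and 22 | [O-]c1c(OCOC)cc(Br)c(OCOC)c1[C@H](c1ccc(OCOC)cc1)[C@H](c1cc(OCOC)cc(OCOC)c1)[S+]1[C@@H]2C[C@@H](CC[C@H]2C)C1(C)C | intermediate (not isolated)
24 | (2S,3S)-5-bromo-2-[3,5-bis(methoxymethoxy)phenyl]-4,7-bis(methoxymethoxy)-3-[4-(methoxymethoxy)phenyl]-2,3-dihydro-1-benzofuran | Brc1cc(OCOC)c2c(c1OCOC)[C@H](c1ccc(OCOC)cc1)[C@@H](c1cc(OCOC)cc(OCOC)c1)O2 | intermediate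
25 | (2S,3S)-5-[(trimethylsilyl)ethynyl] analogue of 24 | C[Si](C)(C)C#Cc1cc(OCOC)c2c(c1OCOC)[C@H](c1ccc(OCOC)cc1)[C@@H](c1cc(OCOC)cc(OCOC)c1)O2 | intermediate (not isolated)
26 | (2S,3S)-5-ethynyl-2-[3,5-bis(methoxymethoxy)phenyl]-4,7-bis(methoxymethoxy)-3-[4-(methoxymethoxy)phenyl]-2,3-dihydro-1-benzofuran | C#Cc1cc(OCOC)c2c(c1OCOC)[C@H](c1ccc(OCOC)cc1)[C@@H](c1cc(OCOC)cc(OCOC)c1)O2 | intermediate
27 | carbon monoxide | [C-]#[O+] | starting material
28 | 1-[2-hydroxy-4,6-bis(methoxymethoxy)-5-methylphenyl]-3-[(2S,3S)-dihydrobenzofuran-5-yl]prop-2-yn-1-one (aryl groups as in 26) | O=C(C#Cc1cc(OCOC)c2c(c1OCOC)[C@H](c1ccc(OCOC)cc1)[C@@H](c1cc(OCOC)cc(OCOC)c1)O2)c1c(O)cc(OCOC)c(C)c1OCOC | intermediate (not isolated)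
29 | 3-(diethylamino)enone from 28 (alkene geometry open) | CCN(CC)C(=CC(=O)c1c(O)cc(OCOC)c(C)c1OCOC)c1cc(OCOC)c2c(c1OCOC)[C@H](c1ccc(OCOC)cc1)[C@@H](c1cc(OCOC)cc(OCOC)c1)O2 | intermediate (not isolated)
30 | 2-{(2S,3S)-2-[3,5-bis(methoxymethoxy)phenyl]-4,7-bis(methoxymethoxy)-3-[4-(methoxymethoxy)phenyl]-2,3-dihydro-1-benzofuran-5-yl}-5,7-bis(methoxymethoxy)-6-methyl-4H-chromen-4-one | O=c1cc(-c2cc(OCOC)c3c(c2OCOC)[C@H](c2ccc(OCOC)cc2)[C@@H](c2cc(OCOC)cc(OCOC)c2)O3)oc2cc(OCOC)c(C)c(OCOC)c12 | intermediate
31 | 3-lithio derivative of 30 | [Li]c1c(-c2cc(OCOC)c3c(c2OCOC)[C@H](c2ccc(OCOC)cc2)[C@@H](c2cc(OCOC)cc(OCOC)c2)O3)oc2cc(OCOC)c(C)c(OCOC)c2c1=O | intermediate (not isolated)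
32 | dimethyl 3-boronate of 30 | COB(OC)c1c(-c2cc(OCOC)c3c(c2OCOC)[C@H](c2ccc(OCOC)cc2)[C@@H](c2cc(OCOC)cc(OCOC)c2)O3)oc2cc(OCOC)c(C)c(OCOC)c2c1=O | intermediate (not isolated)
33 | 3-hydroxy derivative of 30 (hepta-MOM flavonol) | Oc1c(-c2cc(OCOC)c3c(c2OCOC)[C@H](c2ccc(OCOC)cc2)[C@@H](c2cc(OCOC)cc(OCOC)c2)O3)oc2cc(OCOC)c(C)c(OCOC)c2c1=O | intermediate
34 | 3-methoxy derivative of 30 (hepta-MOM target) | COc1c(-c2cc(OCOC)c3c(c2OCOC)[C@H](c2ccc(OCOC)cc2)[C@@H](c2cc(OCOC)cc(OCOC)c2)O3)oc2cc(OCOC)c(C)c(OCOC)c2c1=O | intermediate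
35 | 2-[(2S,3S)-2-(3,5-dihydroxyphenyl)-4,7-dihydroxy-3-(4-hydroxyphenyl)-2,3-dihydro-1-benzofuran-5-yl]-5,7-dihydroxy-3-methoxy-6-methyl-4H-chromen-4-one | COc1c(-c2cc(O)c3c(c2O)[C@H](c2ccc(O)cc2)[C@@H](c2cc(O)cc(O)c2)O3)oc2cc(O)c(C)c(O)c2c1=O | target

**Step count.** 17 steps in total. The longest linear sequence is 11 steps (steps 7–17, from 2,5-dihydroxybenzaldehyde 11); steps 1–3 and 4–6 are side branches.

**Steps most likely to fail**

1. Step 12. The ylide may add with poor control of its own face or of the relative approach, giving the cis isomer or low enantiomeric purity, or the quinone methide may dimerise before the ylide captures it. The fallback uses known chemistry, sets out from 20 and returns at 24. Compound 20 is annulated under the same carbonate conditions with the ester-stabilised ylide from (2-ethoxy-2-oxoethyl)dimethylsulfonium bromide, an established trans-selective [4+1] process, to give racemic ethyl trans-5-bromo-4,7-bis(methoxymethoxy)-3-[4-(methoxymethoxy)phenyl]-2,3-dihydro-1-benzofuran-2-carboxylate F1. Saponification with LiOH and classical resolution of the acid as its salt with one enantiomer of 1-phenylethylamine give (2S,3S)-5-bromo-4,7-bis(methoxymethoxy)-3-[4-(methoxymethoxy)phenyl]-2,3-dihydro-1-benzofuran-2-carboxylic acid F2. Nickel/iridium photoredox decarboxylative arylation of this α-oxy acid with 1-iodo-3,5-bis(methoxymethoxy)benzene F3 (MOM protection of 5-iodoresorcinol) should then place the C2 aryl group anti to the C3 aryl group and give 24. The aryl iodide is expected to react in preference to the hindered, electron-rich ring bromide.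

2. Step 14. The aroyl–palladium may be captured by diethylamine to give an amide, coupling may occur without CO insertion and be followed by 5-endo closure to a benzofuran, or oxidative addition at the doubly ortho-substituted electron-rich iodide may be slow. The fallback builds the same alkynone without CO, sets out from 4 and 26 and returns at 28 and then 30. Compound 4 is ortho-formylated (MgCl2, Et3N, paraformaldehyde) to 2-hydroxy-4,6-bis(methoxymethoxy)-5-methylbenzaldehyde F4. The lithium acetylide of 26 (n-BuLi, THF, −78 °C) is added to the phenoxide of F4 to give the propargylic alcohol 1-[2-hydroxy-4,6-bis(methoxymethoxy)-5-methylphenyl]-3-[(2S,3S)-dihydrobenzofuran-5-yl]prop-2-yn-1-ol F5. Oxidation with MnO2 gives 28, which is closed with Et2NH in ethanol to 30.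

3. Step 15. Metalation may occur at the wrong site, either at the doubly benzylic C3–H of the dihydrobenzofuran (epimerisation) or ortho to a MOM ether, or borylation of the hindered C3 anion may be incomplete. The fallback replaces anionic oxygenation by electrophilic oxygenation, sets out from 30 and returns at 33. The C2=C3 bond of 30 is epoxidised with dimethyldioxirane (acetone, 0 °C) to the 2,3-epoxyflavone F6, which opens at C2 and loses the C3 proton on silica gel to give flavonol 33.

**Further compounds**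

F1 | step 12 | rac-ethyl trans-5-bromo-4,7-bis(methoxymethoxy)-3-[4-(methoxymethoxy)phenyl]-2,3-dihydro-1-benzofuran-2-carboxylate (relative configuration drawn) | Brc1cc(OCOC)c2c(c1OCOC)[C@H](c1ccc(OCOC)cc1)[C@@H](C(=O)OCC)O2
F2 | step 12 | (2S,3S)-5-bromo-4,7-bis(methoxymethoxy)-3-[4-(methoxymethoxy)phenyl]-2,3-dihydro-1-benzofuran-2-carboxylic acid | Brc1cc(OCOC)c2c(c1OCOC)[C@H](c1ccc(OCOC)cc1)[C@@H](C(=O)O)O2
F3 | step 12 | 1-iodo-3,5-bis(methoxymethoxy)benzene | COCOc1cc(I)cc(OCOC)c1
F4 | step 14 | 2-hydroxy-4,6-bis(methoxymethoxy)-5-methylbenzaldehyde | O=Cc1c(O)cc(OCOC)c(C)c1OCOC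
F5 | step 14 | 1-[2-hydroxy-4,6-bis(methoxymethoxy)-5-methylphenyl]-3-[(2S,3S)-dihydrobenzofuran-5-yl]prop-2-yn-1-ol (carbinol epimers) | OC(C#Cc1cc(OCOC)c2c(c1OCOC)[C@H](c1ccc(OCOC)cc1)[C@@H](c1cc(OCOC)cc(OCOC)c1)O2)c1c(O)cc(OCOC)c(C)c1OCOC
F6 | step 15 | 2,3-epoxide of flavone 30 (epoxide diastereomers) | O=C1c2c(OCOC)c(C)c(OCOC)cc2OC2(c3cc(OCOC)c4c(c3OCOC)[C@H](c3ccc(OCOC)cc3)[C@@H](c3cc(OCOC)cc(OCOC)c3)O4)OC12
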